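**Retrosynthetic overview**

- The target is all-E (6R)-ε,ψ-carotene. It is cut at C11=C12 and C11'=C12' into an ε-end C15 phosphonium salt, the C10 dialdehyde and an acyclic ψ-end C15 phosphonium salt (two Wittig reactions).
- The strategy rests on one feature: the only stereocentre, C6, is allylic to the ring alkene C4=C5 of the six-membered ε-ring. The C6–C7 bond is therefore made by an anti SN2' attack of a dienylcopper reagent on an isomeric ring that carries the alkene at C5=C6 and a picolinate at C4.
- The (R)-picolinate comes from Corey–Bakshi–Shibata reduction of 2,4,4-trimethylcyclohex-2-enone. The dienyl nucleophile comes from the (E)-enynol by hydrozirconation and iodination.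
- Only one ring is formed, the cyclohexene, in step 1 by Michael addition and aldol condensation of isobutyraldehyde with ethyl vinyl ketone.

Key step: step 7

Remark: positions are given in carotenoid numbering (primed for the ψ half); pseudoionone 21 is taken as its (3E,5E) isomer, the main component of the commercial material, enriched by fractional distillation; cyclopentadienyl ligands are drawn σ-bonded in the line notations.

**Route**

Step 1
Reactants: 1 isobutyraldehyde; 2 ethyl vinyl ketone
Product: 4 2,4,4-trimethylcyclohex-2-en-1-one, via 2,2-dimethyl-5-oxoheptanal 3 (not isolated)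
Conditions: H2SO4 (cat.), toluene, 45 °C, then reflux, Dean–Stark
Reagents that add atoms: none
Why: Acid-catalysed Michael addition of the aldehyde enol to the enone followed by intramolecular aldol condensation (Robinson annulation) should give one enone, because the aldehyde of 3 cannot enolise and only the ethyl-side α-carbon of the ketone can close a six-membered ring onto it.

Step 2
Reactants: 4 2,4,4-trimethylcyclohex-2-en-1-one
Product: 5 (1R)-2,4,4-trimethylcyclohex-2-en-1-ol
Conditions: (3aS)-1-methyl-3,3-diphenyltetrahydro-1H,3H-pyrrolo[1,2-c][1,3,2]oxazaborole [(S)-Me-CBS, 0.15 equiv], BH3·SMe2 (0.7 equiv), THF, −20 °C; MeOH, then aqueous work-up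
Reagents that add atoms: none
Why: In this Corey–Bakshi–Shibata reduction the ketone should bind the ring boron with its larger 2-methylvinyl flank turned away from the catalyst, so that the nitrogen-bound borane delivers hydride to the Si face of the carbonyl and sets the (R)-carbinol, with 1,2-reduction only.

Step 3
Reactants: 5 (1R)-2,4,4-trimethylcyclohex-2-en-1-ol
Product: 6 (1R)-2,4,4-trimethylcyclohex-2-en-1-yl pyridine-2-carboxylate
Conditions: picolinic acid, N,N'-dicyclohexylcarbodiimide, 4-(dimethylamino)pyridine (cat.), CH2Cl2, 0 °C → rt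
Reagents that add atoms: picolinic acid, O=C(O)c1ccccn1
Why: Steglich esterification acylates the secondary alcohol on oxygen without breaking the C–O bond, so the (R) configuration is kept.

Step 4
Reactants: 7 (2E)-3-methylpent-2-en-4-yn-1-ol
Product: 8 tert-butyldimethyl{[(2E)-3-methylpent-2-en-4-yn-1-yl]oxy}silane
Conditions: TBSCl, imidazole, CH2Cl2, 0 °C → rt
Reagents that add atoms: tert-butyldimethylsilyl chloride, CC(C)(C)[Si](C)(C)Cl
Why: Imidazole-promoted silylation of a primary alcohol masks the hydroxyl against the organometallic steps that follow and leaves the enyne untouched.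

Step 5
Reactants: 8 tert-butyldimethyl{[(2E)-3-methylpent-2-en-4-yn-1-yl]oxy}silane
Product: 10 tert-butyl{[(2E,4E)-5-iodo-3-methylpenta-2,4-dien-1-yl]oxy}dimethylsilane, via alkenylzirconocene chloride 9 (not isolated)
Conditions: Cp2Zr(H)Cl (1.2 equiv), THF, rt, dark; then I2, 0 °C
Reagents that add atoms: iodine, II
Why: Hydrozirconation adds Zr–H syn across the terminal alkyne with zirconium on the terminal carbon, the trisubstituted alkene does not react, and iodinolysis of the C–Zr bond with retention should give the (E)-alkenyl iodide.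

Step 6
Reactants: 10 tert-butyl{[(2E,4E)-5-iodo-3-methylpenta-2,4-dien-1-yl]oxy}dimethylsilane
Product: 12 [(1E,3E)-5-(tert-butyldimethylsilyloxy)-3-methylpenta-1,3-dien-1-yl]magnesium bromide, via dienyllithium 11 (not isolated)
Conditions: t-BuLi (2.05 equiv), Et2O, −78 °C; then MgBr2·OEt2 (1.1 equiv), −78 → 0 °C; the solution of 12 is used directly in step 7
Reagents that add atoms: magnesium bromide diethyl etherate, Br[Mg]Br.CCOCC
Why: Iodine–lithium exchange on an alkenyl iodide is fast at −78 °C and keeps the alkene geometry, the second equivalent of t-BuLi destroys the tert-butyl iodide, and transmetalation with MgBr2 gives the Grignard reagent needed for the copper step.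

Step 7
Reactants: 6 (1R)-2,4,4-trimethylcyclohex-2-en-1-yl pyridine-2-carboxylate; 12 [(1E,3E)-5-(tert-butyldimethylsilyloxy)-3-methylpenta-1,3-dien-1-yl]magnesium bromide
Product: 14 tert-butyldimethylsilyl ether of (2E,4E)-3-methyl-5-[(1R)-2,6,6-trimethylcyclohex-2-en-1-yl]penta-2,4-dien-1-ol, via magnesium bis(dienyl)cuprate 13 (not isolated)
Conditions: 12 (2.4 equiv), CuBr·SMe2 (1.2 equiv), THF/Et2O, −40 → 0 °C; then 6, 0 °C; aq. NH4Cl
Reagents that add atoms: none
Why: Two equivalents of 12 and CuBr·SMe2 form cuprate 13, whose magnesium counter-ion is held between the pyridine nitrogen and the carbonyl oxygen of the picolinate; this activates the leaving group and brings the monovalent copper centre to the alkene, which it attacks at ring carbon C3 of 6 (the γ-carbon, C6 of the carotenoid) on the face opposite the C–O bond, and the σ-allyl trivalent copper species so formed reductively eliminates at once, forming C6–C7 with the alkene moved to C4=C5 and the dienyl geometry retained. The closest known reaction type is the copper-mediated anti SN2' substitution of enantioenriched secondary allylic picolinates with aryl- and alkenylmagnesium bromides, which goes with 1,3-chirality transfer. No ring is closed. The new stereocentre C6 is controlled by the (R)-carbinol carbon of 6: the neighbouring 2-methyl group should push the picolinoxy group pseudoaxial, which aligns the C–O bond with the π system, and the ring leaves only the opposite face open, so (R) at the carbinol becomes (R) at C6. The step needs γ- over α-attack and anti over syn delivery, and the chelating leaving group secures both; the γ-carbon lies next to the gem-dimethyl carbon, but cuprates attack the same kind of position readily in conjugate additions to 4,4-dimethylcyclohexenones.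

Step 8
Reactants: 14 tert-butyldimethylsilyl ether of the C15 dienol
Product: 15 (2E,4E)-3-methyl-5-[(1R)-2,6,6-trimethylcyclohex-2-en-1-yl]penta-2,4-dien-1-ol
Conditions: Bu4NF, THF, 0 °C
Reagents that add atoms: none
Why: Fluoride cleaves the Si–O bond selectively, and neither the skipped ring alkene nor the diene reacts under these mild basic conditions.

Step 9
Reactants: 15 (2E,4E)-3-methyl-5-[(1R)-2,6,6-trimethylcyclohex-2-en-1-yl]penta-2,4-dien-1-ol
Product: 16 {(2E,4E)-3-methyl-5-[(1R)-2,6,6-trimethylcyclohex-2-en-1-yl]penta-2,4-dien-1-yl}triphenylphosphonium bromide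
Conditions: PPh3·HBr (1.05 equiv), MeOH, 0 °C → rt, dark; crystallise
Reagents that add atoms: triphenylphosphine hydrobromide, Br.c1ccc(cc1)P(c1ccccc1)c1ccccc1
Why: The phosphonium hydrobromide ionises the allylic alcohol to a pentadienyl cation, which triphenylphosphine captures reversibly at the unhindered terminus C11 to give the conjugated (9E) salt; C6 lies outside the cation, so its configuration should be kept, as is usual for ionylidene-ethanol-type alcohols.

Step 10
Reactants: 16 ε-end C15 phosphonium bromide; 17 (2E,4E,6E)-2,7-dimethylocta-2,4,6-trienedial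
Product: 20 (2E,4E,6E,8E,10E,12E)-2,7,11-trimethyl-13-[(1R)-2,6,6-trimethylcyclohex-2-en-1-yl]trideca-2,4,6,8,10,12-hexaenal, via phosphorus ylide 18 (not isolated), via (11Z)-C25 aldehyde 19 (not isolated)
Conditions: 17 (2 equiv), NaOMe (1.1 equiv), CH2Cl2/MeOH, slow addition of 16, 0 °C → rt, Ar, dark; crude: I2 (cat.), hexane/CH2Cl2, rt, daylight
Reagents that add atoms: none
Why: Wittig olefination of the allylic ylide with one formyl group of the dialdehyde forms C11=C12, the excess of 17 and the slow addition favour mono-olefination, and iodine-catalysed equilibration should convert the sterically strained (11Z) isomer into the all-E aldehyde.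

Step 11
Reactants: 21 (3E,5E)-pseudoionone
Product: 22 (4E,6E)-3,7,11-trimethyldodeca-1,4,6,10-tetraen-3-ol (racemic)
Conditions: CH2=CHMgBr, THF, 0 °C; then H2O
Reagents that add atoms: vinylmagnesium bromide, C=C[Mg]Br
Why: Without copper the vinyl Grignard reagent adds 1,2 to the methyl ketone of the dienone, and the new carbinol centre is lost again in the next step, so its configuration does not matter.

Step 12
Reactants: 22 (4E,6E)-3,7,11-trimethyldodeca-1,4,6,10-tetraen-3-ol
Product: 23 [(2E,4E,6E)-3,7,11-trimethyldodeca-2,4,6,10-tetraen-1-yl]triphenylphosphonium bromide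
Conditions: PPh3·HBr (1.05 equiv), MeOH, 0 °C → rt, dark; crystallise
Reagents that add atoms: triphenylphosphine hydrobromide, Br.c1ccc(cc1)P(c1ccccc1)c1ccccc1
Why: Ionisation of the tertiary allylic alcohol and capture of the extended allyl cation by triphenylphosphine at its primary terminus (allylic transposition) should give the conjugated primary salt, and crystallisation enriches the (2E) isomer.

Step 13
Reactants: 20 all-E C25 aldehyde; 23 ψ-end C15 phosphonium bromide
Product: 26 all-E (6R)-ε,ψ-carotene, via phosphorus ylide 24 (not isolated), via (11'Z)-δ-carotene 25 (not isolated)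
Conditions: 23 (1.3 equiv), NaOMe (1.4 equiv), CH2Cl2/MeOH, 0 °C → rt, Ar, dark; crude: n-heptane, reflux, Ar, dark; crystallise
Reagents that add atoms: none
Why: The second Wittig olefination forms C11'=C12', heating in heptane should relax the strained (11'Z) isomer to the all-E polyene, which crystallises, and neither the mild base nor the heating affects the sp3 stereocentre C6 or the skipped ring alkene.

**Compound list**

1 | isobutyraldehyde (2-methylpropanal) | CC(C)C=O | starting material
2 | ethyl vinyl ketone (pent-1-en-3-one) | CCC(=O)C=C | starting material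
3 | 2,2-dimethyl-5-oxoheptanal | CCC(=O)CCC(C)(C)C=O | intermediate (not isolated)
4 | 2,4,4-trimethylcyclohex-2-en-1-one | CC1=CC(C)(C)CCC1=O | intermediate
5 | (1R)-2,4,4-trimethylcyclohex-2-en-1-ol | O[C@H]1C(C)=CC(C)(C)CC1 | intermediate
6 | (1R)-2,4,4-trimethylcyclohex-2-en-1-yl pyridine-2-carboxylate | O=C(O[C@H]1C(C)=CC(C)(C)CC1)c1ccccn1 | intermediate
7 | (2E)-3-methylpent-2-en-4-yn-1-ol | C#C/C(C)=C/CO | starting material
8 | tert-butyldimethyl{[(2E)-3-methylpent-2-en-4-yn-1-yl]oxy}silane | C#C/C(C)=C/CO[Si](C)(C)C(C)(C)C | intermediate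
9 | chlorobis(cyclopentadienyl)[(1E,3E)-5-(tert-butyldimethylsilyloxy)-3-methylpenta-1,3-dien-1-yl]zirconium | CC(C)(C)[Si](C)(C)OC/C=C(C)/C=C/[Zr](Cl)(C1C=CC=C1)C1C=CC=C1 | intermediate (not isolated)
10 | tert-butyl{[(2E,4E)-5-iodo-3-methylpenta-2,4-dien-1-yl]oxy}dimethylsilane | CC(C)(C)[Si](C)(C)OC/C=C(C)/C=C/I | intermediate
11 | [(1E,3E)-5-(tert-butyldimethylsilyloxy)-3-methylpenta-1,3-dien-1-yl]lithium | CC(C)(C)[Si](C)(C)OC/C=C(C)/C=C/[Li] | intermediate (not isolated)
12 | [(1E,3E)-5-(tert-butyldimethylsilyloxy)-3-methylpenta-1,3-dien-1-yl]magnesium bromide | CC(C)(C)[Si](C)(C)OC/C=C(C)/C=C/[Mg]Br | intermediate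
13 | bromomagnesium bis[(1E,3E)-5-(tert-butyldimethylsilyloxy)-3-methylpenta-1,3-dien-1-yl]cuprate | CC(C)(C)[Si](C)(C)OC/C=C(C)/C=C/[Cu-]/C=C/C(C)=C/CO[Si](C)(C)C(C)(C)C.[Mg+]Br | intermediate (not isolated)
14 | tert-butyldimethyl{[(2E,4E)-3-methyl-5-[(1R)-2,6,6-trimethylcyclohex-2-en-1-yl]penta-2,4-dien-1-yl]oxy}silane | CC(C)(C)[Si](C)(C)OC/C=C(C)/C=C/[C@H]1C(C)=CCCC1(C)C | intermediate
15 | (2E,4E)-3-methyl-5-[(1R)-2,6,6-trimethylcyclohex-2-en-1-yl]penta-2,4-dien-1-ol | OC/C=C(C)/C=C/[C@H]1C(C)=CCCC1(C)C | intermediate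
16 | {(2E,4E)-3-methyl-5-[(1R)-2,6,6-trimethylcyclohex-2-en-1-yl]penta-2,4-dien-1-yl}triphenylphosphonium bromide | [Br-].c1ccc(cc1)[P+](C/C=C(C)/C=C/[C@H]1C(C)=CCCC1(C)C)(c1ccccc1)c1ccccc1 | intermediate
17 | (2E,4E,6E)-2,7-dimethylocta-2,4,6-trienedial | O=C/C(C)=C/C=C/C=C(C)/C=O | starting material
18 | {(2E,4E)-3-methyl-5-[(1R)-2,6,6-trimethylcyclohex-2-en-1-yl]penta-2,4-dien-1-ylidene}triphenylphosphorane | c1ccc(cc1)P(=C/C=C(C)/C=C/[C@H]1C(C)=CCCC1(C)C)(c1ccccc1)c1ccccc1 | intermediate (not isolated)
19 | (2E,4E,6E,8Z,10E,12E)-2,7,11-trimethyl-13-[(1R)-2,6,6-trimethylcyclohex-2-en-1-yl]trideca-2,4,6,8,10,12-hexaenal, the (11Z) isomer in carotenoid numbering | O=C\C(C)=C\C=C\C=C(C)\C=C/C=C(C)/C=C/[C@H]1C(C)=CCCC1(C)C | intermediate (not isolated)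
20 | (2E,4E,6E,8E,10E,12E)-2,7,11-trimethyl-13-[(1R)-2,6,6-trimethylcyclohex-2-en-1-yl]trideca-2,4,6,8,10,12-hexaenal | O=C/C(C)=C/C=C/C=C(C)/C=C/C=C(C)/C=C/[C@H]1C(C)=CCCC1(C)C | intermediate
21 | (3E,5E)-6,10-dimethylundeca-3,5,9-trien-2-one (pseudoionone) | CC(C)=CCC/C(C)=C/C=C/C(C)=O | starting material
22 | (4E,6E)-3,7,11-trimethyldodeca-1,4,6,10-tetraen-3-ol (racemic) | CC(C)=CCC/C(C)=C/C=C/C(C)(O)C=C | intermediate
23 | [(2E,4E,6E)-3,7,11-trimethyldodeca-2,4,6,10-tetraen-1-yl]triphenylphosphonium bromide | CC(C)=CCC/C(C)=C/C=C/C(C)=C/C[P+](c1ccccc1)(c1ccccc1)c1ccccc1.[Br-] | intermediate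
24 | [(2E,4E,6E)-3,7,11-trimethyldodeca-2,4,6,10-tetraen-1-ylidene]triphenylphosphorane | CC(C)=CCC/C(C)=C/C=C/C(C)=C/C=P(c1ccccc1)(c1ccccc1)c1ccccc1 | intermediate (not isolated)
25 | (6R,11'Z)-ε,ψ-carotene | CC(C)=CCC\C(C)=C\C=C\C(C)=C\C=C/C(C)=C/C=C/C=C(C)/C=C/C=C(C)/C=C/[C@H]1C(C)=CCCC1(C)C | intermediate (not isolated)
26 | all-E (6R)-ε,ψ-carotene (δ-carotene) | CC(C)=CCC/C(C)=C/C=C/C(C)=C/C=C/C(C)=C/C=C/C=C(C)/C=C/C=C(C)/C=C/[C@H]1C(C)=CCCC1(C)C | target

**Step count**

Total steps: 13. Longest linear sequence: 8 steps (1, 2, 3, 7, 8, 9, 10, 13; the dienyl branch 4, 5, 6, 7, 8, 9, 10, 13 is equally long).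

**Steps most likely to fail, with fallbacks**

Step 7. The γ-carbon is flanked by the gem-dimethyl carbon, so attack there may be slow. Substitution at the α-carbon, attack of the organometallic on the ester or loss of the anti stereospecificity could then take over.
The fallback sets out from enone 4 and comes back at alcohol 15. It sets C6 by a suprafacial [2,3]-Wittig–Still rearrangement, which delivers carbon on the face of the departing oxygen and therefore needs the enantiomeric carbinol. Reduction of enone 4 with (3aR)-1-methyl-3,3-diphenyltetrahydro-1H,3H-pyrrolo[1,2-c][1,3,2]oxazaborole and BH3·SMe2 should give (1S)-2,4,4-trimethylcyclohex-2-en-1-ol F1 in the same way as step 2. Treatment of F1 with KH and Bu3SnCH2I in THF gives tributyl({[(1S)-2,4,4-trimethylcyclohex-2-en-1-yl]oxy}methyl)stannane F2 as the stannylmethyl ether. Tin–lithium exchange on F2 with n-BuLi in THF at −78 °C and rearrangement of the α-alkoxymethyllithium should lead to [(1R)-2,6,6-trimethylcyclohex-2-en-1-yl]methanol F3 which is (R)-α-cyclogeraniol. Buffered Dess–Martin oxidation of F3 (NaHCO3, CH2Cl2, 0 °C) gives (1R)-2,6,6-trimethylcyclohex-2-ene-1-carbaldehyde F4 which is (R)-α-cyclocitral; it is used cold and at once because its α-hydrogen is labile. Horner–Wadsworth–Emmons reaction of F4 with the anion of ethyl (2E)-4-(diethoxyphosphoryl)-3-methylbut-2-enoate (LiN(SiMe3)2, THF, −78 → 0 °C) gives ethyl (2E,4E)-3-methyl-5-[(1R)-2,6,6-trimethylcyclohex-2-en-1-yl]penta-2,4-dienoate F5 after chromatographic removal of any (2Z) isomer. Reduction of F5 with i-Bu2AlH in CH2Cl2 at −78 °C gives 15.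

Step 10. The mono-aldehyde product may compete with the dialdehyde for the ylide, which would give double olefination and waste salt 16.
The fallback sets out from dialdehyde 17 and comes back at aldehyde 20. The dialdehyde is desymmetrised first, at a stage where material is cheap. Mono-acetalisation with 2,2-dimethylpropane-1,3-diol (pyridinium p-toluenesulfonate, toluene, rt) gives (2E,4E,6E)-7-(5,5-dimethyl-1,3-dioxan-2-yl)-2-methylocta-2,4,6-trienal F6 which is separated from bis-acetal and recovered 17. Wittig reaction of F6 with ylide 18 (from 16 and NaOMe) gives the C25 acetal 5,5-dimethyl-2-{(2E,4E,6E,8E,10E,12E)-7,11-dimethyl-13-[(1R)-2,6,6-trimethylcyclohex-2-en-1-yl]trideca-2,4,6,8,10,12-hexaen-2-yl}-1,3-dioxane F7 together with its isomer that is Z at the new double bond. Dilute aqueous H2SO4 in THF at 0 °C releases the aldehyde from F7 and the iodine equilibration of step 10 then gives 20.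

Step 13. Stereoconvergence may be incomplete: the new C11'=C12' bond forms as an E/Z mixture, less strained Z isomers carried in from salt 23 may persist, and long heating of the polyene may cause oxidative loss.
The fallback sets out from alcohol 22 and comes back at target 26. The Wittig salt is replaced by a phosphonate, so that the olefination itself is E-selective and no heating is needed. PBr3 with pyridine in Et2O at −10 °C converts 22 with allylic transposition into (2E,4E,6E)-1-bromo-3,7,11-trimethyldodeca-2,4,6,10-tetraene F8 as the main isomer. Michaelis–Arbuzov reaction of F8 with P(OEt)3 at 90 °C gives diethyl [(2E,4E,6E)-3,7,11-trimethyldodeca-2,4,6,10-tetraen-1-yl]phosphonate F9 with loss of bromoethane. Deprotonation of F9 with KOt-Bu in THF/DMSO at −20 °C and Horner–Wadsworth–Emmons reaction with aldehyde 20 should give 26 directly.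

**Further compounds**

F1 | step 7 | (1S)-2,4,4-trimethylcyclohex-2-en-1-ol | O[C@@H]1C(C)=CC(C)(C)CC1
F2 | step 7 | tributyl({[(1S)-2,4,4-trimethylcyclohex-2-en-1-yl]oxy}methyl)stannane | CCCC[Sn](CCCC)(CCCC)CO[C@@H]1C(C)=CC(C)(C)CC1
F3 | step 7 | [(1R)-2,6,6-trimethylcyclohex-2-en-1-yl]methanol | OC[C@H]1C(C)=CCCC1(C)C
F4 | step 7 | (1R)-2,6,6-trimethylcyclohex-2-ene-1-carbaldehyde | O=C[C@H]1C(C)=CCCC1(C)C
F5 | step 7 | ethyl (2E,4E)-3-methyl-5-[(1R)-2,6,6-trimethylcyclohex-2-en-1-yl]penta-2,4-dienoate | CCOC(=O)/C=C(C)/C=C/[C@H]1C(C)=CCCC1(C)C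
F6 | step 10 | (2E,4E,6E)-7-(5,5-dimethyl-1,3-dioxan-2-yl)-2-methylocta-2,4,6-trienal | O=C/C(C)=C/C=C/C=C(C)/C1OCC(C)(C)CO1
F7 | step 10 | 5,5-dimethyl-2-{(2E,4E,6E,8E,10E,12E)-7,11-dimethyl-13-[(1R)-2,6,6-trimethylcyclohex-2-en-1-yl]trideca-2,4,6,8,10,12-hexaen-2-yl}-1,3-dioxane | CC1(C)COC(/C(C)=C/C=C/C=C(C)/C=C/C=C(C)/C=C/[C@H]2C(C)=CCCC2(C)C)OC1
F8 | step 13 | (2E,4E,6E)-1-bromo-3,7,11-trimethyldodeca-2,4,6,10-tetraene | CC(C)=CCC/C(C)=C/C=C/C(C)=C/CBr
F9 | step 13 | diethyl [(2E,4E,6E)-3,7,11-trimethyldodeca-2,4,6,10-tetraen-1-yl]phosphonate | CCOP(=O)(C/C=C(C)/C=C/C=C(C)/CCC=C(C)C)OCC
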